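**Retrosynthetic overview**
1. Target 8 ⇒ 6: the bridgehead C–O bond (and the bridgehead C–H) come from syn hydroboration–oxidation of the tetrasubstituted alkene of C2-symmetric 6, on the face away from both aryl groups.
2. 6 ⇒ 5: both ring C–O bonds (O–CHAr) and both benzylic stereocentres come from one enantioselective palladium-catalysed oxidative double cycloetherification of an achiral (E,E)-diene diol.
3. 5 ⇒ 4 ⇒ 1 + 2: ester reduction, then a double Stobbe condensation of veratraldehyde with dimethyl succinate.
4. Ring order: ring A (first oxypalladation) and ring B (allylic etherification) close in the same flask in step 3; no other ring-forming step is needed.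

Assumption: the target is taken exactly as drawn, i.e. (3R,3aR,6S,6aS), cis-fused, with each aryl group trans to the neighbouring bridgehead substituent.
Assumption: the sense of induction of the palladium–ligand pair in step 3 cannot be predicted with certainty; the (S)-ligand is written, and its mirror image is used if the first run gives the antipode of 6.

**Step 1**
Reactants: 1 3,4-dimethoxybenzaldehyde (2.2 equiv); 2 dimethyl succinate
Product: 4 dimethyl (2E,3E)-2,3-bis(3,4-dimethoxybenzylidene)butanedioate, via disodium dicarboxylate 3 (not isolated)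
Conditions: NaOMe, MeOH, reflux; evaporate; then MeI, DMF, 25 °C
Reagents that add atoms: iodomethane, CI
Why: Double Stobbe condensation, in which each aldol adduct lactonises onto the neighbouring ester and opens by E1cB elimination to the favoured (E)-arylidene carboxylate (aryl trans to the carboxyl group), followed by SN2 O-methylation of the dicarboxylate; no stereocentre is formed.

**Step 2**
Reactants: 4 dimethyl (2E,3E)-2,3-bis(3,4-dimethoxybenzylidene)butanedioate
Product: 5 (2E,3E)-2,3-bis(3,4-dimethoxybenzylidene)butane-1,4-diol
Conditions: i-Bu2AlH (5 equiv), CH2Cl2, −78 → 0 °C; aq. KNaC4H4O6 work-up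
Reagents that add atoms: none
Why: 1,2-Reduction of the α,β-unsaturated esters by i-Bu2AlH gives the allylic alcohols without touching the alkenes, so the (E,E) geometry is carried over unchanged.

**Step 3**
Reactants: 5 (2E,3E)-2,3-bis(3,4-dimethoxybenzylidene)butane-1,4-diol
Product: 6 (1R,4R)-1,4-bis(3,4-dimethoxyphenyl)-1H,3H,4H,6H-furo[3,4-c]furan
Conditions: Pd(OCOCF3)2 (10 mol %), (S)-4-tert-butyl-2-(pyridin-2-yl)-4,5-dihydro-1,3-oxazole (12 mol %), 1,4-benzoquinone (1.5 equiv), 2,6-di-tert-butylpyridine (20 mol %), 3 Å MS, THF, 0 °C
Reagents that add atoms: none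
Why: Proposed new method: a cationic divalent palladium centre held by the chiral pyridine–oxazoline binds one face of one of the two homotopic styrenyl alkenes, and the hydroxymethyl group of the other half adds anti to the metal at the electron-rich benzylic terminus (5-endo oxypalladation; ring A, first stereocentre); the catalyst-bound η3-allyl species is then opened at its benzylic terminus by the second hydroxymethyl group, again anti to the metal (ring B, second stereocentre), and benzoquinone returns zerovalent palladium to the divalent state. Because both oxygens enter the same face of an (E,E)-diene, the two aryl groups must end cis (the C2-symmetric isomer), and the ligand decides which enantiomer forms. The closest known reaction type is the Bäckvall palladium/benzoquinone 1,4-dialkoxylation of conjugated dienes (cis addition by two anti attacks) combined with enantioselective Wacker-type cycloetherification under pyridine–oxazoline ligands; neither has been shown as a double intramolecular closure on a 2,3-bis(hydroxymethyl)-1,4-diaryl diene.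

**Step 4**
Reactants: 6 (1R,4R)-1,4-bis(3,4-dimethoxyphenyl)-1H,3H,4H,6H-furo[3,4-c]furan
Product: 8 (3R,3aR,6S,6aS)-3,6-bis(3,4-dimethoxyphenyl)tetrahydro-1H,3H-furo[3,4-c]furan-3a(4H)-ol, via tertiary alkylborane 7 (not isolated)
Conditions: BH3·THF (3 equiv), THF, 0 → 25 °C; then NaOH, H2O2, H2O, 0 → 25 °C
Reagents that add atoms: hydrogen peroxide, OO
Why: Brown hydroboration–oxidation adds H and B syn to the alkene face opposite both aryl groups (the two alkene carbons are homotopic, so regiochemistry is moot) and oxidation with retention gives the cis-fused tertiary alcohol, which sets C3a and C6a with both aryl groups trans to the bridgehead OH and H.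

**Compound list**
1 | 3,4-dimethoxybenzaldehyde (veratraldehyde) | COc1ccc(C=O)cc1OC | starting material
2 | dimethyl succinate | COC(=O)CCC(=O)OC | starting material
3 | disodium (2E,3E)-2,3-bis(3,4-dimethoxybenzylidene)butanedioate (each aryl trans to its carboxylate) | COc1ccc(/C=C(C(=O)[O-])\C(C(=O)[O-])=C/c2ccc(OC)c(OC)c2)cc1OC.[Na+].[Na+] | intermediate (not isolated)
4 | dimethyl (2E,3E)-2,3-bis(3,4-dimethoxybenzylidene)butanedioate | COc1ccc(/C=C(C(=O)OC)\C(C(=O)OC)=C/c2ccc(OC)c(OC)c2)cc1OC | intermediate
5 | (2E,3E)-2,3-bis(3,4-dimethoxybenzylidene)butane-1,4-diol (each aryl trans to its CH2OH) | COc1ccc(/C=C(CO)\C(CO)=C/c2ccc(OC)c(OC)c2)cc1OC | intermediate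
6 | (1R,4R)-1,4-bis(3,4-dimethoxyphenyl)-1H,3H,4H,6H-furo[3,4-c]furan (two 2,5-dihydrofurans sharing the tetrasubstituted alkene; both aryl groups on the same face) | COc1ccc([C@H]2OCC3=C2CO[C@@H]3c2ccc(OC)c(OC)c2)cc1OC | intermediate
7 | [(3S,3aS,6S,6aS)-3,6-bis(3,4-dimethoxyphenyl)hexahydrofuro[3,4-c]furan-3a-yl]borane (BH2 on C3a cis to H on C6a, both trans to the aryl groups) | COc1ccc([C@H]2OC[C@@]3(B)[C@@H](c4ccc(OC)c(OC)c4)OC[C@@H]23)cc1OC | intermediate (not isolated)
8 | (3R,3aR,6S,6aS)-3,6-bis(3,4-dimethoxyphenyl)tetrahydro-1H,3H-furo[3,4-c]furan-3a(4H)-ol | COc1ccc([C@H]2OC[C@@]3(O)[C@@H](c4ccc(OC)c(OC)c4)OC[C@@H]23)cc1OC | target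

**Totals**
Total step count: 4. Longest linear sequence: 4 (from 1 and 2).

**Steps most likely to fail**

Step 3 (the proposed new step). The risks are oxidation of the allylic alcohols to enals through palladium alkoxides, a mixed syn/anti course that would give the achiral trans-diaryl isomer, modest enantioselectivity, and ionisation of the acid-labile product. The fallback uses known chemistry only; it sets out from 5 and comes back at 6. Sharpless asymmetric epoxidation of both allylic alcohols (Ti(OiPr)4, L-(+)-diethyl tartrate, t-BuOOH, 4 Å MS, CH2Cl2, −20 °C) gives the bis-epoxide [(2S,2'S,3S,3'S)-3,3'-bis(3,4-dimethoxyphenyl)-2,2'-bioxirane-2,2'-diyl]dimethanol F1, in the (2S,3S) sense established for (E)-2-substituted cinnamyl alcohols. Catalytic camphorsulfonic acid in CH2Cl2 at −20 °C then lets each hydroxymethyl group open the benzylic carbon of the neighbouring epoxide (5-endo, inversion), giving (3R,3aS,6R,6aS)-3,6-bis(3,4-dimethoxyphenyl)tetrahydro-1H,3H-furo[3,4-c]furan-3a,6a-diol F2. In F2 each aryl is cis to its adjacent bridgehead hydroxyl, which is also the thermodynamically preferred arrangement, so any SN1 leakage is self-correcting. Thiocarbonyldiimidazole and DMAP in toluene at 110 °C give the cyclic thionocarbonate of that diol F3, and Corey–Winter olefination with 1,3-dimethyl-2-phenyl-1,3,2-diazaphospholidine in THF at 40 °C removes both bridgehead oxygens stereospecifically to give 6.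

Step 1. The second condensation on the carboxylate salt can stall at the mono-arylidene half-ester or give E/Z mixtures. The fallback sets out from 1 and comes back at 4. Wittig olefination of 1 with methyl 2-bromo-2-(triphenylphosphoranylidene)acetate (CH2Cl2, 25 °C) gives methyl (2Z)-2-bromo-3-(3,4-dimethoxyphenyl)prop-2-enoate F4. Reductive homocoupling of this vinyl bromide (NiBr2(PPh3)2 cat., Zn, Et4NI, THF, 50 °C) joins the two α-carbons with retention of alkene geometry and delivers 4.

Step 4. The tetrasubstituted alkene may hydroborate slowly, and the β-alkoxy borane 7 may fragment by elimination. The fallback sets out from 6 and comes back at 8. Mukaiyama radical hydration (Mn(dpm)3, i.e. tris(2,2,6,6-tetramethylheptane-3,5-dionato)manganese Mn(C11H19O2)3, cat., PhSiH3, O2, i-PrOH/CH2Cl2, 0 °C) delivers the hydrogen atom and then dioxygen to the face opposite the aryl groups. The cis ring fusion is enforced by ring strain, giving (3R,3aR,6S,6aS)-3a-hydroperoxy-3,6-bis(3,4-dimethoxyphenyl)hexahydrofuro[3,4-c]furan F5, which PPh3 reduces in the same flask to 8.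

**Further compounds**
F1 | step 3 | [(2S,2'S,3S,3'S)-3,3'-bis(3,4-dimethoxyphenyl)-2,2'-bioxirane-2,2'-diyl]dimethanol | OC[C@@]1(O[C@H]1c1ccc(OC)c(OC)c1)[C@@]1(CO)O[C@H]1c1ccc(OC)c(OC)c1
F2 | step 3 | (3R,3aS,6R,6aS)-3,6-bis(3,4-dimethoxyphenyl)tetrahydro-1H,3H-furo[3,4-c]furan-3a,6a-diol | COc1ccc([C@H]2OC[C@]3(O)[C@@H](c4ccc(OC)c(OC)c4)OC[C@]23O)cc1OC
F3 | step 3 | cyclic 3a,6a-thionocarbonate of F2 (same configuration) | COc1ccc([C@H]2OC[C@]3(OC(=S)O5)[C@@H](c4ccc(OC)c(OC)c4)OC[C@]235)cc1OC
F4 | step 1 | methyl (2Z)-2-bromo-3-(3,4-dimethoxyphenyl)prop-2-enoate | COC(=O)/C(Br)=C/c1ccc(OC)c(OC)c1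
F5 | step 4 | (3R,3aR,6S,6aS)-3a-hydroperoxy-3,6-bis(3,4-dimethoxyphenyl)hexahydrofuro[3,4-c]furan | COc1ccc([C@H]2OC[C@@]3(OO)[C@@H](c4ccc(OC)c(OC)c4)OC[C@@H]23)cc1OC
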